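All four ring stereocentres (C1, C6, C7, C8; cadinane numbering) sit on two bonds of cyclohexane ring B, C1–C6 (the ring fusion) and C7–C8. Both are forged at once by an intramolecular Diels–Alder reaction of an acyclic precursor: a (1E,3Z)-1-acyloxy-3-silyloxydiene (C8=C9–C10=C1), already carrying the side-chain ester, adds to a Z-alkene (C6=C7) whose alkynyl group is the latent acrylic acid. The step closes rings A and B together and sets C1, C6, C7 and C8. A temporary silyloxy stereocentre at C5 dictates the absolute sense and is later erased by 1,3-transposition to the C15 alcohol.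

Key step: step 10

Remark: atoms are numbered as in cadinane: C1 and C6 are the ring-fusion carbons, C7 bears the C11(=C13)–C12 acrylic unit, C8 the acyloxy group, C10 the C14 methylidene, C4 the C15 hydroxymethyl; ring A is C1–C6, ring B is C1, C6–C10.
Remark: the ProPhenol enantiomer in step 5 is the one that gives the 6R carbinol; (S,S) is assumed by analogy with additions to enals.
Remark: CIP descriptors of intermediates change with substituent priorities while the spatial arrangement is conserved; the SMILES strings are authoritative.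

Step 1
Reactants: 1 (R)-2,2-dimethyl-1,3-dioxolane-4-carbaldehyde
Product: 2 (4S)-4-ethynyl-2,2-dimethyl-1,3-dioxolane
Conditions: dimethyl (1-diazo-2-oxopropyl)phosphonate, K2CO3, MeOH, 0 °C to rt
Reagents that add atoms: dimethyl (1-diazo-2-oxopropyl)phosphonate, CC(=O)C(=[N+]=[N-])P(=O)(OC)OC
Why: Seyferth–Gilbert homologation in the Ohira–Bestmann variant converts the aldehyde into the terminal alkyne under mild carbonate conditions that should leave the dioxolane stereocentre untouched (R to S is a priority change only).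

Step 2
Reactants: 2 (4S)-4-ethynyl-2,2-dimethyl-1,3-dioxolane
Product: 3 2-[(4S)-2,2-dimethyl-1,3-dioxolan-4-yl]prop-2-enoic acid
Conditions: Pd(OAc)2 (2 mol%), 2-PyPPh2 (8 mol%), MeSO3H (4 mol%), CO (10 bar), H2O (10 equiv), THF, 45 °C
Reagents that add atoms: carbon monoxide, [C-]#[O+]; water, O
Why: Markovnikov (branched-selective) palladium-catalysed hydroxycarbonylation of a terminal alkyne places the carboxyl group on the internal carbon, and ligand in excess of the acid should keep the acetonide intact.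

Step 3
Reactants: 4 1,4-bis(trimethylsilyl)buta-1,3-diyne
Product: 6 buta-1,3-diyn-1-yl(trimethyl)silane, via lithium diynide 5 (not isolated)
Conditions: MeLi·LiBr (1.0 equiv), Et2O, 0 °C to rt; then H2O
Reagents that add atoms: none
Why: Selective mono-desilylation by attack of methyllithium at one silicon gives the lithium diynide and Me4Si, and protonation releases the terminal diyne.

Step 4
Reactants: 7 methyl 6-oxohexanoate
Product: 8 methyl 5-formylhex-5-enoate
Conditions: aq. CH2O (37%), pyrrolidine (10 mol%), EtCO2H (10 mol%), i-PrOH, 45 °C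
Reagents that add atoms: formaldehyde, C=O
Why: Organocatalytic α-methylenation (enamine Mannich condensation then elimination) of the aldehyde installs the C4=C15 methylidene, and the ester is inert.

Step 5
Reactants: 8 methyl 5-formylhex-5-enoate; 6 buta-1,3-diyn-1-yl(trimethyl)silane
Product: 9 methyl (6R)-6-hydroxy-5-methylidene-10-(trimethylsilyl)deca-7,9-diynoate
Conditions: (S,S)-ProPhenol (20 mol%), Me2Zn (3 equiv), Ph3PO (40 mol%), toluene, 4 °C
Reagents that add atoms: none
Why: Zinc–ProPhenol-catalysed enantioselective alkynylation of an enal with a 1,3-diyne, in which the chiral dinuclear zinc alkynyl complex differentiates the aldehyde faces and so sets the carbinol stereocentre (6R, the future C5).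

Step 6
Reactants: 9 methyl (6R)-6-hydroxy-5-methylidene-10-(trimethylsilyl)deca-7,9-diynoate
Product: 10 methyl (6S,7Z)-6-hydroxy-5-methylidene-10-(trimethylsilyl)dec-7-en-9-ynoate
Conditions: Rieke zinc (excess), THF/MeOH/H2O, 65 °C
Reagents that add atoms: none
Why: Hydroxyl-directed cis-semireduction of the propargylic triple bond of a 2,4-diyn-1-ol by activated zinc gives the Z-enyne by syn delivery of two hydrogens, while the silyl-capped alkyne, the ester and the 1,1-disubstituted alkene should survive (R to S is a priority change only).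

Step 7
Reactants: 10 methyl (6S,7Z)-6-hydroxy-5-methylidene-10-(trimethylsilyl)dec-7-en-9-ynoate
Product: 12 (8S,9Z)-8-hydroxy-7-methylidene-12-(trimethylsilyl)dodec-9-ene-1,11-diyn-3-one, via Weinreb amide 11 (not isolated)
Conditions: MeNHOMe·HCl (2 equiv), i-PrMgCl (5 equiv), THF, −20 °C; then HC≡CMgBr (4 equiv), 0 °C to rt; inverse quench into cold aq. NaHSO4
Reagents that add atoms: ethynylmagnesium bromide, C#C[Mg]Br; N,O-dimethylhydroxylamine hydrochloride, CNOC.Cl (its atoms stay in 11 only)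
Why: Weinreb ketone synthesis in one pot, in which the magnesium amide converts the ester into the N-methoxy-N-methylamide whose chelated adduct with the ethynyl Grignard reagent collapses to the ynone only on acidic quench, the hydroxyl riding as its alkoxide and the C-silyl group preventing metalation of the enyne.

Step 8
Reactants: 12 (8S,9Z)-8-hydroxy-7-methylidene-12-(trimethylsilyl)dodec-9-ene-1,11-diyn-3-one; 3 2-[(4S)-2,2-dimethyl-1,3-dioxolan-4-yl]prop-2-enoic acid
Product: 13 (1E,8S,9Z)-8-hydroxy-7-methylidene-3-oxo-12-(trimethylsilyl)dodeca-1,9-dien-11-yn-1-yl 2-[(4S)-2,2-dimethyl-1,3-dioxolan-4-yl]prop-2-enoate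
Conditions: N-methylmorpholine (10 mol%), CH2Cl2, 0 °C to rt
Reagents that add atoms: none
Why: Amine-catalysed conjugate (oxa-Michael) addition of the carboxylic acid to the terminal ynone gives the thermodynamically preferred E β-acyloxy enone, the carboxylate out-competing the secondary alcohol under a weakly nucleophilic base.

Step 9
Reactants: 13 (1E,8S,9Z)-8-hydroxy-7-methylidene-3-oxo-12-(trimethylsilyl)dodeca-1,9-dien-11-yn-1-yl 2-[(4S)-2,2-dimethyl-1,3-dioxolan-4-yl]prop-2-enoate
Product: 14 (1E,3Z,8S,9Z)-3,8-bis[(tert-butyldimethylsilyl)oxy]-7-methylidene-12-(trimethylsilyl)dodeca-1,3,9-trien-11-yn-1-yl 2-[(4S)-2,2-dimethyl-1,3-dioxolan-4-yl]prop-2-enoate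
Conditions: TBSOTf (2.5 equiv), Et3N (4 equiv), CH2Cl2, −78 to 0 °C
Reagents that add atoms: tert-butyldimethylsilyl trifluoromethanesulfonate, CC(C)(C)[Si](C)(C)OS(=O)(=O)C(F)(F)F
Why: Soft enolisation (silyl triflate and amine) at the only enolisable position gives the cross-conjugated silyl dienol ether of a Danishefsky-type diene with the Z geometry usual for acyclic ketones, and silylates the C5 hydroxyl in the same operation.

Step 10
Reactants: 14 (1E,3Z,8S,9Z)-3,8-bis[(tert-butyldimethylsilyl)oxy]-7-methylidene-12-(trimethylsilyl)dodeca-1,3,9-trien-11-yn-1-yl 2-[(4S)-2,2-dimethyl-1,3-dioxolan-4-yl]prop-2-enoate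
Product: 15 (1R,2R,4aS,8S,8aR)-4,8-bis[(tert-butyldimethylsilyl)oxy]-7-methylidene-1-[(trimethylsilyl)ethynyl]-1,2,4a,5,6,7,8,8a-octahydronaphthalen-2-yl 2-[(4S)-2,2-dimethyl-1,3-dioxolan-4-yl]prop-2-enoate
Conditions: toluene (2 mM), BHT (cat.), Et3N (0.1 equiv), 130 °C, sealed tube
Reagents that add atoms: none
Why: Thermal, concerted, suprafacial [4+2] cycloaddition in which the nucleophilic diene terminus C1 bonds to C6 and the acyloxy-bearing terminus C8 to C7; the closest known reaction type is the type 1 intramolecular Diels–Alder reaction of decatrienes carrying a silyloxy-substituted diene. Ring B is the six-membered cycloadduct ring itself, and ring A closes as the fused six-membered ring through the four-atom tether C2–C5 in a chair-like anti (trans-fused) transition state. The cis relation of H1 and H8 follows from the E,Z diene (C2 and the acyloxy group both outside), the cis relation of H6 and H7 from the Z alkene, and the trans ring fusion from the anti tether, which places the alkynyl group exo and hence trans to O8. The selectivity needed is anti over syn tether and one diene face: the bulky silyloxy group on C10, cis to C2, should destabilise the syn (cis-fused) transition state as a steric directing group, and the linear Z substituent has no endo preference to oppose it. The C5 stereocentre sets the absolute sense because A(1,3) strain with the cis alkynyl group forces H5 into the alkene plane, so the C5 silyloxy group becomes equatorial and anti to the approaching diene, whereas attack on the other face would put it syn-axial to the alkynyl group. High dilution should suppress intermolecular addition to the side-chain acrylate.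

Step 11
Reactants: 15 cycloadduct (silyl enol ether)
Product: 16 (1R,2S,4aS,8S,8aR)-8-[(tert-butyldimethylsilyl)oxy]-7-methylidene-4-oxo-1-[(trimethylsilyl)ethynyl]decahydronaphthalen-2-yl 2-[(4S)-2,2-dimethyl-1,3-dioxolan-4-yl]prop-2-enoate
Conditions: HF·pyridine, pyridine, THF, −10 to 0 °C
Reagents that add atoms: none
Why: Acidic fluoride protodesilylates the silyl enol ether by C9-protonation without a free enolate, so the β-acyloxy group should not be expelled, and this cleavage is far faster than that of the alkyl TBS ether, the C–SiMe3 bond or the acetonide.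

Step 12
Reactants: 16 C10 ketone
Product: 17 (1R,2S,4aS,8S,8aS)-8-[(tert-butyldimethylsilyl)oxy]-4,7-dimethylidene-1-[(trimethylsilyl)ethynyl]decahydronaphthalen-2-yl 2-[(4S)-2,2-dimethyl-1,3-dioxolan-4-yl]prop-2-enoate
Conditions: Zn, CH2Br2, TiCl4 (preformed Lombardo reagent), THF/CH2Cl2, 0 °C to rt
Reagents that add atoms: dibromomethane, BrCBr
Why: Takai–Lombardo methylenation with the non-basic titanium–zinc methylene reagent is ketone-selective, so the β-acyloxy ketone should be methylenated without elimination, epimerisation at C1 or attack on either ester.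

Step 13
Reactants: 17 bis-exocyclic diene
Product: 18 (1R,2S,4aS,8S,8aS)-1-ethynyl-8-hydroxy-4,7-dimethylidenedecahydronaphthalen-2-yl 2-[(4S)-2,2-dimethyl-1,3-dioxolan-4-yl]prop-2-enoate
Conditions: TBAF (4 equiv), AcOH (2 equiv), THF, 0 °C to rt
Reagents that add atoms: none
Why: Fluoride-mediated desilylation cleaves the secondary TBS ether and the alkynyl C–Si bond, the acetic acid buffer guarding against acyl migration and conjugate addition to the acrylate.

Step 14
Reactants: 18 C5 allylic alcohol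
Product: 19 (1R,2S,4aS,8aS)-1-ethynyl-7-(hydroxymethyl)-4-methylidene-1,2,3,4,4a,5,6,8a-octahydronaphthalen-2-yl 2-[(4S)-2,2-dimethyl-1,3-dioxolan-4-yl]prop-2-enoate
Conditions: Ph3SiOReO3 (5 mol%), Et2O, −50 to 0 °C
Reagents that add atoms: none
Why: Perrhenate-catalysed 1,3-transposition of an allylic alcohol through a cyclic perrhenate ester shift should equilibrate towards the trisubstituted endocyclic C4=C5 alkene with the unhindered primary C15 alcohol, erasing the temporary C5 stereocentre.

Step 15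
Reactants: 19 terminal alkyne
Product: 20 2-[(1R,2S,4aS,8aS)-2-({2-[(4S)-2,2-dimethyl-1,3-dioxolan-4-yl]prop-2-enoyl}oxy)-7-(hydroxymethyl)-4-methylidene-1,2,3,4,4a,5,6,8a-octahydronaphthalen-1-yl]prop-2-enoic acid
Conditions: Pd(OAc)2 (3 mol%), 2-PyPPh2 (12 mol%), MeSO3H (6 mol%), CO (10 bar), H2O (20 equiv), THF, 45 °C
Reagents that add atoms: carbon monoxide, [C-]#[O+]; water, O
Why: Markovnikov palladium-catalysed hydroxycarbonylation turns the terminal alkyne into the 2-substituted acrylic acid (C11=C13, C12), the alkyne inserting far faster than any alkene and excess water out-competing the allylic alcohol.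

Step 16
Reactants: 20 acetonide-protected acid
Product: 21 2-[(1R,2S,4aS,8aS)-2-{[(3S)-3,4-dihydroxy-2-methylidenebutanoyl]oxy}-7-(hydroxymethyl)-4-methylidene-1,2,3,4,4a,5,6,8a-octahydronaphthalen-1-yl]prop-2-enoic acid
Conditions: AcOH/H2O (4:1), 35 °C
Reagents that add atoms: none
Why: Mild acid-catalysed acetal hydrolysis frees the diol, and the acidic medium and low temperature should avoid the base-promoted lactonisation of the 4-hydroxy ester and spare the allylic alcohol and exocyclic alkenes.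

Compound list
1 | (R)-2,2-dimethyl-1,3-dioxolane-4-carbaldehyde | O=C[C@H]1COC(C)(C)O1 | starting material
2 | (4S)-4-ethynyl-2,2-dimethyl-1,3-dioxolane | C#C[C@H]1COC(C)(C)O1 | intermediate
3 | 2-[(4S)-2,2-dimethyl-1,3-dioxolan-4-yl]prop-2-enoic acid | C=C(C(=O)O)[C@H]1COC(C)(C)O1 | intermediate
4 | 1,4-bis(trimethylsilyl)buta-1,3-diyne | C[Si](C)(C)C#CC#C[Si](C)(C)C | starting material
5 | lithium 4-(trimethylsilyl)buta-1,3-diyn-1-ide | [Li]C#CC#C[Si](C)(C)C | intermediate
6 | buta-1,3-diyn-1-yl(trimethyl)silane | C#CC#C[Si](C)(C)C | intermediate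
7 | methyl 6-oxohexanoate | COC(=O)CCCCC=O | starting material
8 | methyl 5-formylhex-5-enoate | COC(=O)CCCC(=C)C=O | intermediate
9 | methyl (6R)-6-hydroxy-5-methylidene-10-(trimethylsilyl)deca-7,9-diynoate | COC(=O)CCCC(=C)[C@@H](O)C#CC#C[Si](C)(C)C | intermediate
10 | methyl (6S,7Z)-6-hydroxy-5-methylidene-10-(trimethylsilyl)dec-7-en-9-ynoate | COC(=O)CCCC(=C)[C@@H](O)/C=C\C#C[Si](C)(C)C | intermediate
11 | (6S,7Z)-6-hydroxy-N-methoxy-N-methyl-5-methylidene-10-(trimethylsilyl)dec-7-en-9-ynamide | CON(C)C(=O)CCCC(=C)[C@@H](O)/C=C\C#C[Si](C)(C)C | intermediate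
12 | (8S,9Z)-8-hydroxy-7-methylidene-12-(trimethylsilyl)dodec-9-ene-1,11-diyn-3-one | C#CC(=O)CCCC(=C)[C@@H](O)/C=C\C#C[Si](C)(C)C | intermediate
13 | (1E,8S,9Z)-8-hydroxy-7-methylidene-3-oxo-12-(trimethylsilyl)dodeca-1,9-dien-11-yn-1-yl 2-[(4S)-2,2-dimethyl-1,3-dioxolan-4-yl]prop-2-enoate | C=C(C(=O)O/C=C/C(=O)CCCC(=C)[C@@H](O)/C=C\C#C[Si](C)(C)C)[C@H]1COC(C)(C)O1 | intermediate
14 | (1E,3Z,8S,9Z)-3,8-bis[(tert-butyldimethylsilyl)oxy]-7-methylidene-12-(trimethylsilyl)dodeca-1,3,9-trien-11-yn-1-yl 2-[(4S)-2,2-dimethyl-1,3-dioxolan-4-yl]prop-2-enoate | C=C(C(=O)O/C=C/C(O[Si](C)(C)C(C)(C)C)=C/CCC(=C)[C@@H](O[Si](C)(C)C(C)(C)C)/C=C\C#C[Si](C)(C)C)[C@H]1COC(C)(C)O1 | intermediate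
15 | (1R,2R,4aS,8S,8aR)-4,8-bis[(tert-butyldimethylsilyl)oxy]-7-methylidene-1-[(trimethylsilyl)ethynyl]-1,2,4a,5,6,7,8,8a-octahydronaphthalen-2-yl 2-[(4S)-2,2-dimethyl-1,3-dioxolan-4-yl]prop-2-enoate (trans-fused; H6/H7 cis; C7 alkynyl and C8 acyloxy trans-diaxial; C5 silyloxy equatorial) | C[Si](C)(C)C#C[C@H]1[C@H]2[C@H](O[Si](C)(C)C(C)(C)C)C(=C)CC[C@@H]2C(O[Si](C)(C)C(C)(C)C)=C[C@@H]1OC(=O)C(=C)[C@H]3COC(C)(C)O3 | intermediate
16 | (1R,2S,4aS,8S,8aR)-8-[(tert-butyldimethylsilyl)oxy]-7-methylidene-4-oxo-1-[(trimethylsilyl)ethynyl]decahydronaphthalen-2-yl 2-[(4S)-2,2-dimethyl-1,3-dioxolan-4-yl]prop-2-enoate | C[Si](C)(C)C#C[C@H]1[C@H]2[C@H](O[Si](C)(C)C(C)(C)C)C(=C)CC[C@@H]2C(=O)C[C@@H]1OC(=O)C(=C)[C@H]3COC(C)(C)O3 | intermediate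
17 | (1R,2S,4aS,8S,8aS)-8-[(tert-butyldimethylsilyl)oxy]-4,7-dimethylidene-1-[(trimethylsilyl)ethynyl]decahydronaphthalen-2-yl 2-[(4S)-2,2-dimethyl-1,3-dioxolan-4-yl]prop-2-enoate | C[Si](C)(C)C#C[C@H]1[C@H]2[C@H](O[Si](C)(C)C(C)(C)C)C(=C)CC[C@@H]2C(=C)C[C@@H]1OC(=O)C(=C)[C@H]3COC(C)(C)O3 | intermediate
18 | (1R,2S,4aS,8S,8aS)-1-ethynyl-8-hydroxy-4,7-dimethylidenedecahydronaphthalen-2-yl 2-[(4S)-2,2-dimethyl-1,3-dioxolan-4-yl]prop-2-enoate | C#C[C@H]1[C@H]2[C@H](O)C(=C)CC[C@@H]2C(=C)C[C@@H]1OC(=O)C(=C)[C@H]3COC(C)(C)O3 | intermediate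
19 | (1R,2S,4aS,8aS)-1-ethynyl-7-(hydroxymethyl)-4-methylidene-1,2,3,4,4a,5,6,8a-octahydronaphthalen-2-yl 2-[(4S)-2,2-dimethyl-1,3-dioxolan-4-yl]prop-2-enoate | C#C[C@H]1[C@H]2C=C(CO)CC[C@@H]2C(=C)C[C@@H]1OC(=O)C(=C)[C@H]3COC(C)(C)O3 | intermediate
20 | 2-[(1R,2S,4aS,8aS)-2-({2-[(4S)-2,2-dimethyl-1,3-dioxolan-4-yl]prop-2-enoyl}oxy)-7-(hydroxymethyl)-4-methylidene-1,2,3,4,4a,5,6,8a-octahydronaphthalen-1-yl]prop-2-enoic acid | C=C(C(=O)O)[C@H]1[C@H]2C=C(CO)CC[C@@H]2C(=C)C[C@@H]1OC(=O)C(=C)[C@H]3COC(C)(C)O3 | intermediate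
21 | 2-[(1R,2S,4aS,8aS)-2-{[(3S)-3,4-dihydroxy-2-methylidenebutanoyl]oxy}-7-(hydroxymethyl)-4-methylidene-1,2,3,4,4a,5,6,8a-octahydronaphthalen-1-yl]prop-2-enoic acid | C=C(C(=O)O)[C@H]1[C@H]2C=C(CO)CC[C@@H]2C(=C)C[C@@H]1OC(=O)C(=C)[C@H](O)CO | target

Total step count: 16. Longest linear sequence: 13 steps (steps 4 to 16, from methyl 6-oxohexanoate 7).

Steps most likely to fail

Step 10. The unactivated Z-alkene may cycloadd too slowly, so that the dienyl ester degrades by acyl transfer or reacts through its acrylate before ring closure; anti/syn tether selectivity may also be incomplete. Fallback, setting out from 12: PMe3-catalysed addition of 4-methoxybenzyl alcohol to the ynone gives the E β-(4-methoxybenzyloxy) enone F1. TBSOTf/Et3N converts it into the 1-alkoxy-3-silyloxy diene F2, which is more electron-rich than the dienyl ester and carries no acrylate. Its intramolecular Diels–Alder reaction at lower temperature should give the cycloadduct F3. HF·pyridine then gives the β-alkoxy ketone F4, Lombardo methylenation the methylidene compound F5, and DDQ the axial C8 alcohol F6. Esterification of F6 with acid 3 (2,4,6-trichlorobenzoyl chloride, Et3N, DMAP, toluene) returns to the route at 17.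

Step 15. Branched selectivity may erode at the hindered axial alkyne, or a palladium hydride may isomerise the exocyclic alkenes. Fallback, setting out from 19: Mo(CO)3(CNtBu)3-catalysed hydrostannation with Bu3SnH places tin on the internal carbon to give the 2-stannyl alkene F7. Iododestannylation with I2 gives the 2-iodoalkene F8. Hydroxycarbonylation (Pd(PPh3)4, CO 1 atm, K2CO3, H2O/DMF, then acidification) returns to the route at 20.

Step 14. The transposition equilibrium may stall, or the perrhenate may ionise the allylic alcohol and cause elimination. Fallback, setting out from 18: acetylation (Ac2O, pyridine, DMAP) gives the secondary allylic acetate F9. A PdCl2(MeCN)2-catalysed 1,3-acetate shift (THF, rt) gives the primary allylic acetate F10. Methanolysis (K2CO3, MeOH, 0 °C) returns to the route at 19.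

Further compounds
F1 | step 10 | (1E,8S,9Z)-8-hydroxy-1-[(4-methoxybenzyl)oxy]-7-methylidene-12-(trimethylsilyl)dodeca-1,9-dien-11-yn-3-one | COc1ccc(CO/C=C/C(=O)CCCC(=C)[C@@H](O)/C=C\C#C[Si](C)(C)C)cc1
F2 | step 10 | (1E,3Z,8S,9Z)-3,8-bis[(tert-butyldimethylsilyl)oxy]-1-[(4-methoxybenzyl)oxy]-7-methylidene-12-(trimethylsilyl)dodeca-1,3,9-trien-11-yne | COc1ccc(CO/C=C/C(O[Si](C)(C)C(C)(C)C)=C/CCC(=C)[C@@H](O[Si](C)(C)C(C)(C)C)/C=C\C#C[Si](C)(C)C)cc1
F3 | step 10 | 4-methoxybenzyl ether analogue of 15 (C8 ether, C10 silyl enol ether) | C[Si](C)(C)C#C[C@H]1[C@H]2[C@H](O[Si](C)(C)C(C)(C)C)C(=C)CC[C@@H]2C(O[Si](C)(C)C(C)(C)C)=C[C@@H]1OCc3ccc(OC)cc3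
F4 | step 10 | 4-methoxybenzyl ether analogue of 16 (C10 ketone) | C[Si](C)(C)C#C[C@H]1[C@H]2[C@H](O[Si](C)(C)C(C)(C)C)C(=C)CC[C@@H]2C(=O)C[C@@H]1OCc3ccc(OC)cc3
F5 | step 10 | 4-methoxybenzyl ether analogue of 17 (C10 methylidene) | C[Si](C)(C)C#C[C@H]1[C@H]2[C@H](O[Si](C)(C)C(C)(C)C)C(=C)CC[C@@H]2C(=C)C[C@@H]1OCc3ccc(OC)cc3
F6 | step 10 | C8 alcohol: 8-[(tert-butyldimethylsilyl)oxy]-4,7-dimethylidene-1-[(trimethylsilyl)ethynyl]decahydronaphthalen-2-ol, configuration as in 17 | C[Si](C)(C)C#C[C@H]1[C@H]2[C@H](O[Si](C)(C)C(C)(C)C)C(=C)CC[C@@H]2C(=C)C[C@@H]1O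
F7 | step 15 | 2-stannyl alkene: 19 with the ethynyl group replaced by 1-(tributylstannyl)ethenyl | C=C([Sn](CCCC)(CCCC)CCCC)[C@H]1[C@H]2C=C(CO)CC[C@@H]2C(=C)C[C@@H]1OC(=O)C(=C)[C@H]3COC(C)(C)O3
F8 | step 15 | 2-iodoalkene: 19 with the ethynyl group replaced by 1-iodoethenyl | C=C(I)[C@H]1[C@H]2C=C(CO)CC[C@@H]2C(=C)C[C@@H]1OC(=O)C(=C)[C@H]3COC(C)(C)O3
F9 | step 14 | C5 acetate of 18 | C#C[C@H]1[C@H]2[C@H](OC(C)=O)C(=C)CC[C@@H]2C(=C)C[C@@H]1OC(=O)C(=C)[C@H]3COC(C)(C)O3
F10 | step 14 | C15 acetate of 19 | C#C[C@H]1[C@H]2C=C(COC(C)=O)CC[C@@H]2C(=C)C[C@@H]1OC(=O)C(=C)[C@H]3COC(C)(C)O3
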